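Readings and results are simulated with constants of no real substance.

Each flask is a stirred vessel of constant volume holding 3.0 mM of free catalyst, and I count what that catalyst does.

| flask | substrate | reagent | free catalyst | impurity | remark | time |
|---|---|---|---|---|---|---|
| south | 0.30 M | 0.315 M | 3 mM | 1 mM | run made earlier |  |
| north | 0.30 M | 0.315 M | 3 mM | 0.50 mM | run made earlier |  |
| north-west | 0.30 M | 0.315 M | 3 mM | 2 mM | run made earlier |  |
| north-east | 0.60 M | 0.315 M | 3 mM | 1 mM | run made earlier |  |
| noon | 0.30 M (in portions, 3, over 2.0 h) | 0.315 M | 3.0 mM | 1.0 mM | first portion at the start, last at 2.0 h | 10 h |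
| summer | 0.30 M | 0.315 M (fed, over 2.0 h) | 3.0 mM | 1.0 mM | all else is in the flask from the start; the feed brings no volume worth counting | 10 h |
| dawn | 0.30 M (fed, over 12 min) | 0.315 M | 3.0 mM | 1.0 mM | all else is in the flask from the start; the feed brings no volume worth counting | 10 h |
| spring | 0.30 M (fed, over 2.0 h) | 0.315 M | 3.0 mM | 1.0 mM | all else is in the flask from the start; the feed brings no volume worth counting | 10 h |
| autumn | 0.30 M | 0.315 M | 3.0 mM | 1.0 mM | everything together at the start | 10 h |

- south (time / h: product / %, substrate / %): 1.00: 4, 94; 2.00: 13, 84; 3.00: 21, 79; 4.00: 29, 70; 5.00: 31, 67; 6.00: 39, 60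
- north (time / h: product / %, substrate / %): 0.500: 5, 97; 0.833: 4, 91; 1.33: 10, 90; 2.00: 17, 84; 4.00: 29, 71; 6.00: 40, 59
- north-west (time / h: product / %, substrate / %): 1.00: 9, 88; 2.00: 14, 84; 3.00: 20, 78; 4.00: 27, 72; 5.00: 28, 71; 6.00: 33, 65
- north-east (time / h: product / %, substrate / %): 1.33: 5, 92; 2.50: 9, 88; 4.00: 15, 85; 5.00: 17, 84; 6.00: 24, 81

(readings scatter by 1.5 percentage points)



1. the flask with the highest amount of product, in percent of the substrate charged ("all alike" if they lie within 1.5 percentage points) (noon / summer / dawn / spring / autumn / all alike)
2. final product, as a percentage of the substrate charged, in noon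
3. final product, as a percentage of the substrate charged, in summer
4. final product, as a percentage of the substrate charged, in dawn
5. final product, as a percentage of the substrate charged, in spring
6. final product, as a percentage of the substrate charged, in autumn

I count turnovers: product made per catalyst charged, the turnover number. At 4.00 h the south run stands at 29.0, and the north-east run, with twice the substrate, stands at 30.0. So these two readings show no response of the count to the substrate charge. But I assume each turnover takes one reagent, so from the reading at 6.00 h I reckon that the south run has 0.198 M of reagent left from 0.315 M.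

The south curve is too scattered to show its bend, so I commit to an assumption: the pace follows reagent, as a pseudo-first-order loss. Read off that one south reading, with its scatter, the constant of that loss is 0.0774 h⁻¹. I carry N, the turnovers made in 10 h by 3.0 mM of catalyst, which comes to 56.6. In autumn I reckon that as 56.6 % of the substrate charged. The feeds in summer and spring end at 2.0 h, early in the 10 h, and I place them behind autumn.

The forecast names autumn, with 63 % (57 % to 69 %) there, 62.5 % for dawn, and 61 %, 61 % and 61 % for noon, summer and spring. It holds that “reagent order looks near zero too”, whereas I take the order as one, and my autumn figure stands lower than its figure.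

The flasks give noon 51.6 %, summer 50.9 %, dawn 52.2 %, spring 47.7 % and autumn 54.1 %, so autumn is highest.

    substrate + free catalyst → catalyst intermediate A (k = 40.0 M⁻¹ min⁻¹)
    reagent + catalyst intermediate A → catalyst intermediate B (k = 0.690 M⁻¹ min⁻¹)
    catalyst intermediate B → released group + catalyst intermediate C (k = 13.0 min⁻¹)
    catalyst intermediate C → free catalyst + product (k = 0.400 min⁻¹)
    free catalyst + impurity → spent catalyst (k = 81.0 M⁻¹ min⁻¹)

Autumn's count is 54.1 turnovers against my N of 56.6, with 48.3 % of its reagent left at 10.0 h. The neighbouring flask is spring with 0.75 M of substrate. Carried over unchanged, N gives 22.6 % of that larger charge. That neighbouring flask gives 20.7 %, with 79.0 % of its substrate left, and that is 51.8 turnovers.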